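Remark on the chemistry: the target is achiral, so every intermediate with stereocentres is carried as a racemate (13 and 17 as diastereomer mixtures); Ar stands throughout for 4,6-bis(benzyloxy)-7-(2-methylbut-3-en-2-yl)benzofuran-2-yl, and 3,5-bis(benzyloxy)phenol is taken as purchasable.

## Analysis of the target

The target 25 is an achiral 2-arylbenzofuran. A benzofuran (ring A the benzo ring, ring B the furan) carries at its C2 the C5 carbon of a 2,2-dimethylchroman (ring C the benzene ring, ring D the dihydropyran; chroman atoms O1, C2–C4, C4a, C5–C8, C8a). Ring A is a phloroglucinol pattern with oxygen on C4, C6 and C7a and a 2-methylbut-3-en-2-yl (1,1-dimethylallyl) group on C7, wedged between the C6 hydroxyl and the furan oxygen. There is no stereocentre and no stereogenic double bond, so configuration matters only in intermediates and can be spent freely. The delicate parts are three phenols on electron-rich rings, the tert-alkyl aryl ether of ring D and, above all, the 1,1-dimethylallyl group: its vinyl end forbids hydrogenolysis, and strong acid can detach it, shift it or close it onto the C6 hydroxyl. Two substitution problems make the synthesis hard: a quaternary benzylic carbon on the most crowded carbon of ring A, and ring C, a 1,2,3,5-tetrasubstituted benzene (aryl on C5, hydroxyl on C7, pyran fused at C4a/C8a) that is not reached cleanly from a resorcinol. The strategy rests on one feature of ring C: C8a with its oxygen O1 and C4a with its arm C4–C3–C2 are the carbonyl carbon, ring oxygen and α-carbon of lactone 12, and the neighbouring biaryl carbon C5 is an exocyclic arylidene carbon on that lactone. The remaining ring carbons C6, C7 (with its oxygen) and C8 are the central, ketone and methyl carbons of acetoacetate 16, so ring C can be built as a cyclohexane-1,3-dione and aromatised late.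

## Retrosynthetic reasoning

**25 ⇒ 24.** The two O–benzyl bonds on ring A are cut last. Ethers are needed because the route runs through alkoxide, amide bases, hydride and a 190 °C rearrangement. Benzyl is chosen because it survives all of these, and its removal must be non-hydrogenolytic because of the vinyl group. The forward step has to cleave two aryl benzyl ethers at low temperature without touching the 1,1-dimethylallyl group or the tert-alkyl ether of ring D.

**24 ⇒ 21.** Ring C is taken one oxidation level down, to the vinylogous ester 21 with sp3 carbons at C4a, C5 and C6. This turns a benzene ring into something that carbonyl condensations can assemble. Forward, a single dehydrogenation across C5–C6 is needed; the resulting dienone is a phenol tautomer and aromatises by itself.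

**21 ⇒ 18.** The enol ether bond O1–C8a is cut and an ester carbon is put back on C6, giving the hydroxy dione ester 18. Forward, acid must remove the tert-butyl ester, decarboxylate and let the tertiary hydroxyl condense with a dione carbonyl. Because the arm sits on C4a, only C8a is within reach of a six-membered closure, so ring D cannot form in the wrong place.

**18 ⇒ 15 + 16.** This is the central disconnection: bonds C5–C6 and C8–C8a are cut, releasing the arylidene lactone 15 and acetoacetate 16. It is made here because these two bonds are a conjugate addition and an acyl substitution on the same lactone, and every atom of 15 and 16 stays in 18. The positions of aryl group, arm and both oxygens on ring C follow from connectivity alone, with no directing effects to manage. Forward, the enolate of 16 must add 1,4 and its methyl carbon must then acylate on the lactone carbonyl.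

**15 ⇒ 10 + 12; 12 ⇒ 11.** The exocyclic C5=C4a double bond is an aldol condensation between aldehyde 10 and lactone 12. Lactone 12 comes from anhydride 11 by two methyl additions to one carbonyl. This keeps the lactone branch to one step and makes the assembly convergent.

**10 ⇒ 9 ⇒ 8 ⇒ 5 + 6.** The aldehyde is reached from ester 8 through alcohol 9 by two reliable redox steps. Ring B is then opened at O1–C2 and C2–C3, which leads to salicylaldehyde 5 and bromoacetate 6. The annulation needs only a phenol next to a formyl group.

**5 ⇒ 4 ⇒ 3 ⇒ 1 + 2.** The formyl carbon is removed from the one free carbon ortho to the hydroxyl of 4. The bond from ring A to the quaternary carbon is traced back through a [3,3] shift to the prenyl ether 3, and 3 to phenol 1 and bromide 2. Both ortho carbons of 3 are equivalent, so the rearrangement has only one ortho product.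

## Alternatives that were turned down

**Alternative 1: ring A built on a furan by ketene–alkyne benzannulation.**
- Disconnection: benzofuran bonds C4–C5, C6–C7 and C3a–C4 are cut, leaving the furylacetyl chloride A2 (already carrying the chroman and the 1,1-dimethylallyl group) and the siloxyalkyne A3.
- Forward key step: an amine base dehydrohalogenates A2 to a ketene, which undergoes [2+2] cycloaddition with A3. Heating opens the four-membered ring and the resulting dienyl ketene closes by a six-electron electrocyclisation onto furan C3. Tautomerisation gives A1 with the C4 hydroxyl free and the C6 oxygen silylated.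
- For: all six positions of ring A are fixed by the mechanism. The quaternary carbon arrives with the ketene, so no aromatic Claisen rearrangement is needed. The end-game is a fluoride desilylation, which is gentler on the 1,1-dimethylallyl group than a Lewis acid. On these points it is stronger than the chosen plan.
- Against: the ketene must form at a carbon bearing a tert-alkyl group and then create a second quaternary centre next to the first; hindered ketene formation is slow and electron-rich heteroaryl ketenes dimerise. A3 is a sensitive reagent. Most important, the chroman with its C5 carbon substituent and C7 oxygen has to be supplied ready-made, so the ring C pattern is moved to a separate branch and not solved.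
- Comparison: two branches of several steps each precede the key step, so the count is no shorter. The chosen route offers cheap carbonyl chemistry and a ring C pattern set by connectivity; it pays for this with an acid step and a Lewis-acid deprotection near the 1,1-dimethylallyl group.

**Alternative 2: rings C and D together by [2+2+2] cyclotrimerisation.**
- Disconnection: chroman bonds C4a–C8a, C5–C6 and C7–C8 are cut at once, giving the ynol-ether diyne A5 and the ethynylboronate A6.
- Forward key step: a cyclopentadienyl ruthenium chloride catalyst couples the two alkynes of A5 to a metallacycle, A6 inserts and reductive elimination gives the arylboronate A4. Oxidation of the C–B bond and removal of the methoxymethyl groups would finish.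
- For: ring C is made aromatic directly, so no dehydrogenation is needed, and two rings form in one operation at room temperature. O1/C8a and C4/C4a are fixed by the tether just as in the chosen plan. In redox economy and in steps after the key step it is stronger.
- Against: an ethynyl ether of a tertiary carbinol fragments easily to a ketene and an alkene and has to be made and carried. The orientation of A6 (boron on C7 or on C6) rests only on a steric preference of the catalyst, here facing a very bulky benzofuranyl group on the diyne terminus. The vinyl group of ring A is a possible competing π-partner. Acetal removal at the end needs protic acid next to the 1,1-dimethylallyl group.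
- Comparison: overall length is similar once A5 is prepared. The chosen route gives up elegance and accepts a dehydrogenation step, and in return offers robust intermediates, no regiochemical choice for the three-carbon partner and no precious-metal cycloaddition on a fragile substrate.

**Alternative 3: Friedel–Crafts cyclodehydration closing ring B.**
- Disconnection: furan bond C3–C3a is cut (and before it O1–C2, by O-alkylation of a ring A phenol), leading to the α-aryloxy-α-aryl acetaldehyde A8.
- Forward key step: a boron Lewis acid activates the aldehyde of A8, the single free ortho carbon of the aryl ether attacks it, and loss of water aromatises ring B to give the tribenzyl ether A7.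
- For: it is the most convergent and the shortest way to join the two halves, and the closure has no regiochemical choice because the other ortho carbon is blocked. In step economy it is stronger than the chosen plan.
- Against: the phenoxide to be alkylated is flanked by the tert-alkyl group and must displace a secondary benzylic leaving group beside an ortho-substituted aryl ring. A8 is readily enolised and can expel phenoxide. The Lewis acid meets a 1,1-dimethylallyl group on a trioxygenated ring. The chroman half again has to arrive with the 5,7-pattern, which brings back the resorcinol regiochemistry problem. Three benzyl groups then leave under the same Lewis acid as in the chosen route.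
- Comparison: shorter on paper, but its two hardest operations sit on the most hindered and most acid-sensitive site. The chosen route places its risk in a base-mediated annulation whose regiochemistry cannot come out wrong.

Key step: step 10

## Route

**Step 1**
Reactants: 1 3,5-bis(benzyloxy)phenol; 2 1-bromo-3-methylbut-2-ene
Product: 3 1,3-bis(benzyloxy)-5-[(3-methylbut-2-en-1-yl)oxy]benzene
Conditions: K2CO3, acetone, 56 °C
Reagents that add atoms: none
Why: Williamson ether synthesis; the phenoxide of 1 displaces bromide from the primary allylic bromide by SN2, and carbonate in acetone favours O- over C-alkylation.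

**Step 2**
Reactants: 3 1,3-bis(benzyloxy)-5-[(3-methylbut-2-en-1-yl)oxy]benzene
Product: 4 3,5-bis(benzyloxy)-2-(2-methylbut-3-en-2-yl)phenol
Conditions: PhNEt2, 190 °C, Ar
Reagents that add atoms: none
Why: Aromatic Claisen rearrangement; the [3,3] shift delivers the dimethyl-substituted allyl terminus to an ortho carbon (both are equivalent), and the amine solvent speeds enolisation of the ortho-dienone to the phenol before a second shift can occur.

**Step 3**
Reactants: 4 3,5-bis(benzyloxy)-2-(2-methylbut-3-en-2-yl)phenol
Product: 5 4,6-bis(benzyloxy)-2-hydroxy-3-(2-methylbut-3-en-2-yl)benzaldehyde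
Conditions: MgCl2, Et3N, (CH2O)n, MeCN, 80 °C; then 1 M HCl
Reagents that add atoms: paraformaldehyde (as formaldehyde), C=O
Why: Magnesium-mediated ortho-formylation (Casnati–Skattebøl); the chloromagnesium phenoxide delivers formaldehyde to the only free ortho carbon and a second formaldehyde oxidises the benzylic alkoxide by hydride transfer, so the para carbon between the benzyloxy groups is not attacked.

**Step 4**
Reactants: 5 4,6-bis(benzyloxy)-2-hydroxy-3-(2-methylbut-3-en-2-yl)benzaldehyde; 6 ethyl bromoacetate
Product: 8 ethyl 4,6-bis(benzyloxy)-7-(2-methylbut-3-en-2-yl)benzofuran-2-carboxylate, via aryloxyacetate 7 (not isolated)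
Conditions: K2CO3, DMF, 25 → 110 °C
Reagents that add atoms: none
Why: Rap–Stoermer-type benzofuran annulation; O-alkylation gives 7, whose ester enolate adds to the ortho formyl group (5-exo-trig aldol) and loses water to aromatise ring B, forming O1–C2 and C2–C3.

**Step 5**
Reactants: 8 ethyl 4,6-bis(benzyloxy)-7-(2-methylbut-3-en-2-yl)benzofuran-2-carboxylate
Product: 9 [4,6-bis(benzyloxy)-7-(2-methylbut-3-en-2-yl)benzofuran-2-yl]methanol
Conditions: iBu2AlH (2.5 equiv), CH2Cl2, −78 → 0 °C; aq. KNaC4H4O6 (potassium sodium tartrate)
Reagents that add atoms: none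
Why: Hydride reduction of the ester through the aldehyde to the primary alcohol; benzyl ethers, the furan and the isolated vinyl group are inert to iBu2AlH at low temperature.

**Step 6**
Reactants: 9 [4,6-bis(benzyloxy)-7-(2-methylbut-3-en-2-yl)benzofuran-2-yl]methanol
Product: 10 4,6-bis(benzyloxy)-7-(2-methylbut-3-en-2-yl)benzofuran-2-carbaldehyde
Conditions: MnO2, CH2Cl2, 25 °C
Reagents that add atoms: none
Why: MnO2 oxidises the activated heteroaryl carbinol to the aldehyde without over-oxidation and leaves the alkene and ethers alone.

**Step 7**
Reactants: 11 glutaric anhydride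
Product: 12 6,6-dimethyltetrahydro-2H-pyran-2-one
Conditions: MeMgBr (2.2 equiv), THF, −20 → 25 °C; then 2 M HCl
Reagents that add atoms: methylmagnesium bromide, C[Mg]Br
Why: Double Grignard addition; the first equivalent opens the anhydride to the magnesium 5-oxohexanoate, the second adds to the ketone faster than to the carboxylate, and acidification lactonises the 5-hydroxy acid.

**Step 8**
Reactants: 12 6,6-dimethyltetrahydro-2H-pyran-2-one; 10 4,6-bis(benzyloxy)-7-(2-methylbut-3-en-2-yl)benzofuran-2-carbaldehyde
Product: 13 3-[Ar(hydroxy)methyl]-6,6-dimethyltetrahydro-2H-pyran-2-one (mixture of diastereomers)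
Conditions: LiN(iPr)2, THF, −78 °C; then 10, −78 °C; aq. NH4Cl
Reagents that add atoms: none
Why: Directed aldol addition of the lithium enolate of the lactone to a non-enolisable aldehyde; the two new stereocentres form unselectively, which is of no consequence because step 9 removes both.

**Step 9**
Reactants: 13 3-[Ar(hydroxy)methyl]-6,6-dimethyltetrahydro-2H-pyran-2-one
Product: 15 (E)-3-(Ar-methylene)-6,6-dimethyltetrahydro-2H-pyran-2-one, via mesylate 14 (not isolated)
Conditions: MsCl, Et3N, CH2Cl2, 0 °C; then DBU, 0 → 25 °C
Reagents that add atoms: none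
Why: Mesylation followed by E1cB elimination through the lactone enolate; this enolate-mediated pathway should give the more stable (E)-alkene, with the benzofuranyl group anti to the lactone carbonyl, from either diastereomer of 13.

**Step 10**
Reactants: 15 (E)-3-(Ar-methylene)-6,6-dimethyltetrahydro-2H-pyran-2-one; 16 tert-butyl acetoacetate
Product: 18 tert-butyl 6-Ar-5-(3-hydroxy-3-methylbutyl)-2,4-dioxocyclohexane-1-carboxylate (racemic all-trans), via Michael adduct 17 (not isolated)
Conditions: 16 (1.5 equiv), KOtBu (2.5 equiv), tBuOH/THF, 25 → 70 °C; then 1 M HCl, 0 °C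
Reagents that add atoms: none
Why: Proposed new method: the potassium enolate of 16 adds through its central carbon to the arylidene carbon of 15 in a conjugate addition (chroman bond C5–C6), giving adduct 17 as its enolates. Proton exchange exposes a small share of the methyl-ketone enolate, which attacks the lactone carbonyl; the tetrahedral intermediate expels the ring oxygen as a tertiary alkoxide (bond C8–C8a), and deprotonation of the acidic 1,3-dione pulls all earlier equilibria forward. The closest known reaction is the tandem Michael–Claisen condensation of acetoacetic esters with cinnamates and other acyclic unsaturated esters to cyclohexane-1,3-diones; new here is that the acyl donor is a lactone carbonyl whose leaving group stays in the molecule as the future O1. The carbocycle of ring C closes by 6-exo-trig acyl substitution. The three new stereocentres (ester, aryl and side-arm carbons) are under thermodynamic control: the ester and arm carbons are each α to a carbonyl and epimerise under alkoxide, so all three substituents should settle equatorial (all-trans); none is needed later. The step needs 1,4- over 1,2-addition and acylation at the lactone rather than alkoxide-driven lactone opening; the soft stabilised enolate, the s-cis-locked exocyclic enoate and the hindered tert-butoxide (which also cannot exchange the tert-butyl ester) secure this. Only the methyl enolate can reach the lactone carbonyl through a six-membered transition state, since the central carbon would have to close a four-membered ring. The positions of aryl group, arm and oxygens on ring C then follow from connectivity.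

**Step 11**
Reactants: 18 tert-butyl 6-Ar-5-(3-hydroxy-3-methylbutyl)-2,4-dioxocyclohexane-1-carboxylate
Product: 21 (4a,5-trans)-5-Ar-2,2-dimethyl-2,3,4,4a,5,6-hexahydro-7H-chromen-7-one, via keto acid 19 (not isolated), via hydroxy dione 20 (not isolated)
Conditions: TsOH·H2O (20 mol %), toluene, 80 °C
Reagents that add atoms: none
Why: Acid-catalysed loss of 2-methylpropene gives β-keto acid 19, which decarboxylates on warming to 20; the tertiary hydroxyl then condenses with the only carbonyl it can reach in a six-membered ring (C8a), and loss of water gives the conjugated vinylogous ester with ring D closed. The two remaining stereocentres should stay trans, C4a being epimerisable.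

**Step 12**
Reactants: 21 (4a,5-trans)-5-Ar-2,2-dimethyl-2,3,4,4a,5,6-hexahydro-7H-chromen-7-one
Product: 24 5-[4,6-bis(benzyloxy)-7-(2-methylbut-3-en-2-yl)benzofuran-2-yl]-2,2-dimethylchroman-7-ol, via silyl dienol ether 22 (not isolated), via dienone 23 (not isolated)
Conditions: LiN(iPr)2, Me3SiCl, THF, −78 → 0 °C; then Pd(OAc)2 (1.1 equiv), MeCN, 25 °C
Reagents that add atoms: none
Why: Saegusa–Ito dehydrogenation; kinetic deprotonation of the vinylogous ester at C6 and O-silylation give 22, divalent palladium forms the C6-bound enolate on the face away from the aryl group and so syn to H5, and β-hydride elimination gives dienone 23 and zerovalent palladium. Dienone 23 is a keto tautomer of a phenol and loses H4a to aromatise ring C, erasing both stereocentres.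

**Step 13**
Reactants: 24 5-[4,6-bis(benzyloxy)-7-(2-methylbut-3-en-2-yl)benzofuran-2-yl]-2,2-dimethylchroman-7-ol
Product: 25 2-(7-hydroxy-2,2-dimethylchroman-5-yl)-7-(2-methylbut-3-en-2-yl)benzofuran-4,6-diol (CNP0300714.0)
Conditions: BCl3 (6 equiv), C6HMe5 (8 equiv), CH2Cl2, −78 °C; then MeOH, −78 °C
Reagents that add atoms: none
Why: Lewis-acid cleavage of aryl benzyl ethers; BCl3 coordinates the ether oxygens and the benzyl cations are captured by pentamethylbenzene (Friedel–Crafts) and not by the electron-rich rings or the vinyl group. At −78 °C the tert-alkyl aryl ether of ring D and the 1,1-dimethylallyl group should survive.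

## Compound list

1 | 3,5-bis(benzyloxy)phenol | Oc1cc(OCc2ccccc2)cc(OCc2ccccc2)c1 | starting material
2 | 1-bromo-3-methylbut-2-ene | CC(C)=CCBr | starting material
3 | 1,3-bis(benzyloxy)-5-[(3-methylbut-2-en-1-yl)oxy]benzene | CC(C)=CCOc1cc(OCc2ccccc2)cc(OCc2ccccc2)c1 | intermediate
4 | 3,5-bis(benzyloxy)-2-(2-methylbut-3-en-2-yl)phenol | C=CC(C)(C)c1c(O)cc(OCc2ccccc2)cc1OCc1ccccc1 | intermediate
5 | 4,6-bis(benzyloxy)-2-hydroxy-3-(2-methylbut-3-en-2-yl)benzaldehyde | C=CC(C)(C)c1c(O)c(C=O)c(OCc2ccccc2)cc1OCc1ccccc1 | intermediate
6 | ethyl bromoacetate | CCOC(=O)CBr | starting material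
7 | ethyl 2-[3,5-bis(benzyloxy)-2-formyl-6-(2-methylbut-3-en-2-yl)phenoxy]acetate | C=CC(C)(C)c1c(OCC(=O)OCC)c(C=O)c(OCc2ccccc2)cc1OCc1ccccc1 | intermediate
8 | ethyl 4,6-bis(benzyloxy)-7-(2-methylbut-3-en-2-yl)benzofuran-2-carboxylate | C=CC(C)(C)c1c(OCc2ccccc2)cc(OCc2ccccc2)c2cc(C(=O)OCC)oc12 | intermediate
9 | [4,6-bis(benzyloxy)-7-(2-methylbut-3-en-2-yl)benzofuran-2-yl]methanol | C=CC(C)(C)c1c(OCc2ccccc2)cc(OCc2ccccc2)c2cc(CO)oc12 | intermediate
10 | 4,6-bis(benzyloxy)-7-(2-methylbut-3-en-2-yl)benzofuran-2-carbaldehyde | C=CC(C)(C)c1c(OCc2ccccc2)cc(OCc2ccccc2)c2cc(C=O)oc12 | intermediate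
11 | glutaric anhydride | O=C1CCCC(=O)O1 | starting material
12 | 6,6-dimethyltetrahydro-2H-pyran-2-one | CC1(C)CCCC(=O)O1 | intermediate
13 | 3-[Ar(hydroxy)methyl]-6,6-dimethyltetrahydro-2H-pyran-2-one, mixture of diastereomers | C=CC(C)(C)c1c(OCc2ccccc2)cc(OCc2ccccc2)c2cc(C(O)C3CCC(C)(C)OC3=O)oc12 | intermediate
14 | Ar(6,6-dimethyl-2-oxotetrahydro-2H-pyran-3-yl)methyl methanesulfonate | C=CC(C)(C)c1c(OCc2ccccc2)cc(OCc2ccccc2)c2cc(C(OS(C)(=O)=O)C3CCC(C)(C)OC3=O)oc12 | intermediate
15 | (E)-3-(Ar-methylene)-6,6-dimethyltetrahydro-2H-pyran-2-one | C=CC(C)(C)c1c(OCc2ccccc2)cc(OCc2ccccc2)c2cc(/C=C3\CCC(C)(C)OC3=O)oc12 | intermediate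
16 | tert-butyl acetoacetate | CC(=O)CC(=O)OC(C)(C)C | starting material
17 | tert-butyl 2-[Ar(6,6-dimethyl-2-oxotetrahydro-2H-pyran-3-yl)methyl]-3-oxobutanoate, mixture of diastereomers | CC(=O)C(C(=O)OC(C)(C)C)C(c1cc2c(OCc3ccccc3)cc(OCc3ccccc3)c(C(C)(C)C=C)c2o1)C1CCC(C)(C)OC1=O | intermediate
18 | tert-butyl 6-Ar-5-(3-hydroxy-3-methylbutyl)-2,4-dioxocyclohexane-1-carboxylate, racemic, all-trans (one enantiomer drawn, keto form) | O=C1CC(=O)[C@@H](CCC(C)(C)O)[C@H](c2cc3c(OCc4ccccc4)cc(OCc4ccccc4)c(C(C)(C)C=C)c3o2)[C@H]1C(=O)OC(C)(C)C | intermediate
19 | 6-Ar-5-(3-hydroxy-3-methylbutyl)-2,4-dioxocyclohexane-1-carboxylic acid, racemic, all-trans | O=C1CC(=O)[C@@H](CCC(C)(C)O)[C@H](c2cc3c(OCc4ccccc4)cc(OCc4ccccc4)c(C(C)(C)C=C)c3o2)[C@H]1C(=O)O | intermediate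
20 | 5-Ar-4-(3-hydroxy-3-methylbutyl)cyclohexane-1,3-dione, racemic, 4,5-trans | O=C1CC(=O)[C@@H](CCC(C)(C)O)[C@H](c2cc3c(OCc4ccccc4)cc(OCc4ccccc4)c(C(C)(C)C=C)c3o2)C1 | intermediate
21 | 5-Ar-2,2-dimethyl-2,3,4,4a,5,6-hexahydro-7H-chromen-7-one, racemic, 4a,5-trans (drawn 4aS,5R) | O=C1C=C2OC(C)(C)CC[C@H]2[C@H](c2cc3c(OCc4ccccc4)cc(OCc4ccccc4)c(C(C)(C)C=C)c3o2)C1 | intermediate
22 | 5-Ar-2,2-dimethyl-7-(trimethylsilyloxy)-3,4,4a,5-tetrahydro-2H-chromene, racemic, 4a,5-trans | C[Si](C)(C)OC1=C[C@@H](c2cc3c(OCc4ccccc4)cc(OCc4ccccc4)c(C(C)(C)C=C)c3o2)[C@@H]2CCC(C)(C)OC2=C1 | intermediate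
23 | 5-Ar-2,2-dimethyl-2,3,4,4a-tetrahydro-7H-chromen-7-one, racemic | O=C1C=C(c2cc3c(OCc4ccccc4)cc(OCc4ccccc4)c(C(C)(C)C=C)c3o2)[C@@H]2CCC(C)(C)OC2=C1 | intermediate
24 | 5-[4,6-bis(benzyloxy)-7-(2-methylbut-3-en-2-yl)benzofuran-2-yl]-2,2-dimethylchroman-7-ol | C=CC(C)(C)c1c(OCc2ccccc2)cc(OCc2ccccc2)c2cc(-c3cc(O)cc4c3CCC(C)(C)O4)oc12 | intermediate
25 | 2-(7-hydroxy-2,2-dimethylchroman-5-yl)-7-(2-methylbut-3-en-2-yl)benzofuran-4,6-diol (CNP0300714.0) | C=CC(C)(C)c1c(O)cc(O)c2cc(-c3cc(O)cc4c3CCC(C)(C)O4)oc12 | target

## Step count and least certain steps

Total: 13 steps. Longest linear sequence: 12 steps (steps 1–6 and 8–13, from 1); the lactone branch is step 7.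

**Step 10 (key step).** The conjugate addition may be too slow on an α-substituted acceptor whose β-carbon carries an electron-rich benzofuran. Alkoxide-driven opening of the lactone, migration of the exocyclic double bond into the lactone ring or reversal of the Michael addition could then win, or the sequence could stop at the open adduct without acylation. The fallback uses the established version on an acyclic unsaturated ester; it sets out from 10 and returns at 21. Triethyl phosphonoacetate is alkylated with 2 (NaH, THF) to ethyl 2-(diethoxyphosphoryl)-5-methylhex-4-enoate F1. Horner–Wadsworth–Emmons reaction of F1 with 10 gives ethyl (E)-2-(Ar-methylene)-5-methylhex-4-enoate F2, whose alkene geometry is of no consequence. F2 and 16 with KOtBu in tBuOH should undergo Michael addition and Claisen closure with loss of ethoxide to tert-butyl 6-Ar-5-(3-methylbut-2-en-1-yl)-2,4-dioxocyclohexane-1-carboxylate F3. TsOH in warm toluene then removes the ester and decarboxylates to 5-Ar-4-(3-methylbut-2-en-1-yl)cyclohexane-1,3-dione F4 (not isolated), and adds the enol oxygen across the prenyl double bond in the Markovnikov sense, the known acid cyclisation of prenyl 1,3-diones, which gives 21.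

**Step 11.** Protonation at the ring A carbon that bears the 1,1-dimethylallyl group could lead to loss or migration of that group. Ionisation of the tertiary alcohol could also alkylate the electron-rich benzofuran or eliminate, in place of closure on oxygen. The fallback avoids strong acid; it sets out from 15 and returns at 21. Ethyl acetoacetate and NaOEt in ethanol give the classical Michael–Claisen product ethyl 6-Ar-5-(3-hydroxy-3-methylbutyl)-2,4-dioxocyclohexane-1-carboxylate F5. Aqueous NaOH saponifies the ester, and acidification with acetic acid and gentle warming decarboxylates acid 19 to 20, which is isolated. Pyridinium p-toluenesulfonate with molecular sieves in warm toluene then closes the vinylogous ester 21.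

**Step 2.** A second [3,3] shift of the ortho-dienone to the free para carbon between the benzyloxy groups, ring closure of the new phenol onto its own alkene, or simple loss of the prenyl group may erode the rearrangement. The fallback changes the order so that the new phenol is tied up in a hydrogen bond to a formyl group; it sets out from 1 and returns at 5. Ortho-formylation of 1 (MgCl2, Et3N, paraformaldehyde) gives 4,6-bis(benzyloxy)-2-hydroxybenzaldehyde F6. O-Alkylation with 2 (K2CO3, DMF) gives 4,6-bis(benzyloxy)-2-[(3-methylbut-2-en-1-yl)oxy]benzaldehyde F7. Claisen rearrangement of F7 into its only free ortho carbon gives 5 directly.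

**Step 12.** Enolisation may occur at the γ-position in place of C6, the palladium enolate may form on the face that has no syn hydrogen at C5, or divalent palladium may engage the vinyl group or the benzofuran. The fallback is a selenoxide elimination; it sets out from 21 and returns at 24. LiN(iPr)2 and PhSeCl at −78 °C give 5-Ar-2,2-dimethyl-6-(phenylselanyl)-2,3,4,4a,5,6-hexahydro-7H-chromen-7-one F8. One equivalent of 3-chloroperbenzoic acid at −78 °C in the presence of iPr2NH gives the selenoxide F9 (not isolated), whose syn elimination on warming leads to 23 and so to 24.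

**Step 13.** Acid-promoted ring closure of the freed C6 hydroxyl onto the neighbouring alkene, ipso-protonation with loss of the 1,1-dimethylallyl group, or opening of the tert-alkyl ether of ring D could accompany debenzylation. The fallback is nucleophilic and sets out from 24 and returns at 25. NaSEt in DMF at about 130 °C removes the benzyl groups by SN2 attack at the benzylic carbons under basic conditions, where the alkene and ring D are not at risk. The second cleavage is expected to be slower because a dianion must leave. No new compound is isolated on this path (F0).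

## Further compounds

F1 | step 10 | ethyl 2-(diethoxyphosphoryl)-5-methylhex-4-enoate | CCOC(=O)C(CC=C(C)C)P(=O)(OCC)OCC
F2 | step 10 | ethyl (E)-2-(Ar-methylene)-5-methylhex-4-enoate | C=CC(C)(C)c1c(OCc2ccccc2)cc(OCc2ccccc2)c2cc(/C=C(\CC=C(C)C)C(=O)OCC)oc12
F3 | step 10 | tert-butyl 6-Ar-5-(3-methylbut-2-en-1-yl)-2,4-dioxocyclohexane-1-carboxylate, racemic, all-trans | O=C1CC(=O)[C@@H](CC=C(C)C)[C@H](c2cc3c(OCc4ccccc4)cc(OCc4ccccc4)c(C(C)(C)C=C)c3o2)[C@H]1C(=O)OC(C)(C)C
F4 | step 10 | 5-Ar-4-(3-methylbut-2-en-1-yl)cyclohexane-1,3-dione, racemic, 4,5-trans | O=C1CC(=O)[C@@H](CC=C(C)C)[C@H](c2cc3c(OCc4ccccc4)cc(OCc4ccccc4)c(C(C)(C)C=C)c3o2)C1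
F5 | step 11 | ethyl 6-Ar-5-(3-hydroxy-3-methylbutyl)-2,4-dioxocyclohexane-1-carboxylate, racemic, all-trans | O=C1CC(=O)[C@@H](CCC(C)(C)O)[C@H](c2cc3c(OCc4ccccc4)cc(OCc4ccccc4)c(C(C)(C)C=C)c3o2)[C@H]1C(=O)OCC
F6 | step 2 | 4,6-bis(benzyloxy)-2-hydroxybenzaldehyde | O=Cc1c(O)cc(OCc2ccccc2)cc1OCc1ccccc1
F7 | step 2 | 4,6-bis(benzyloxy)-2-[(3-methylbut-2-en-1-yl)oxy]benzaldehyde | CC(C)=CCOc1cc(OCc2ccccc2)cc(OCc2ccccc2)c1C=O
F8 | step 12 | 5-Ar-2,2-dimethyl-6-(phenylselanyl)-2,3,4,4a,5,6-hexahydro-7H-chromen-7-one, racemic, 4a,5-trans | O=C1C=C2OC(C)(C)CC[C@H]2[C@H](c2cc3c(OCc4ccccc4)cc(OCc4ccccc4)c(C(C)(C)C=C)c3o2)C1[Se]c1ccccc1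
F9 | step 12 | 5-Ar-2,2-dimethyl-6-(phenylseleninyl)-2,3,4,4a,5,6-hexahydro-7H-chromen-7-one, racemic, 4a,5-trans | O=C1C=C2OC(C)(C)CC[C@H]2[C@H](c2cc3c(OCc4ccccc4)cc(OCc4ccccc4)c(C(C)(C)C=C)c3o2)C1[Se](=O)c1ccccc1
F0 | step 13 | none | none
A1 | alternative 1 | 2-[2,2-dimethyl-7-(triisopropylsilyloxy)chroman-5-yl]-7-(2-methylbut-3-en-2-yl)-6-(triisopropylsilyloxy)benzofuran-4-ol | C=CC(C)(C)c1c(O[Si](C(C)C)(C(C)C)C(C)C)cc(O)c2cc(-c3cc(O[Si](C(C)C)(C(C)C)C(C)C)cc4c3CCC(C)(C)O4)oc12
A2 | alternative 1 | 2-{5-[2,2-dimethyl-7-(triisopropylsilyloxy)chroman-5-yl]furan-2-yl}-3,3-dimethylpent-4-enoyl chloride | C=CC(C)(C)C(C(=O)Cl)c1ccc(-c2cc(O[Si](C(C)C)(C(C)C)C(C)C)cc3c2CCC(C)(C)O3)o1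
A3 | alternative 1 | (triisopropylsilyloxy)ethyne | C#CO[Si](C(C)C)(C(C)C)C(C)C
A4 | alternative 2 | 2-{5-[4,6-bis(methoxymethoxy)-7-(2-methylbut-3-en-2-yl)benzofuran-2-yl]-2,2-dimethylchroman-7-yl}-4,4,5,5-tetramethyl-1,3,2-dioxaborolane | C=CC(C)(C)c1c(OCOC)cc(OCOC)c2cc(-c3cc(B5OC(C)(C)C(C)(C)O5)cc4c3CCC(C)(C)O4)oc12
A5 | alternative 2 | 2-[5-(ethynyloxy)-5-methylhex-1-yn-1-yl]-4,6-bis(methoxymethoxy)-7-(2-methylbut-3-en-2-yl)benzofuran | C=CC(C)(C)c1c(OCOC)cc(OCOC)c2cc(C#CCCC(C)(C)OC#C)oc12
A6 | alternative 2 | 2-ethynyl-4,4,5,5-tetramethyl-1,3,2-dioxaborolane | C#CB1OC(C)(C)C(C)(C)O1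
A7 | alternative 3 | 4,6-bis(benzyloxy)-2-[7-(benzyloxy)-2,2-dimethylchroman-5-yl]-7-(2-methylbut-3-en-2-yl)benzofuran | C=CC(C)(C)c1c(OCc2ccccc2)cc(OCc2ccccc2)c2cc(-c3cc(OCc4ccccc4)cc4c3CCC(C)(C)O4)oc12
A8 | alternative 3 | 2-[3,5-bis(benzyloxy)-2-(2-methylbut-3-en-2-yl)phenoxy]-2-[7-(benzyloxy)-2,2-dimethylchroman-5-yl]acetaldehyde | C=CC(C)(C)c1c(OCc2ccccc2)cc(OCc2ccccc2)cc1OC(C=O)c1cc(OCc2ccccc2)cc2c1CCC(C)(C)O2
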